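**Plan**
- Retrosynthesis: the three phenols are masked as methyl ethers. The pyranone of the daidzein half is cut at O1′–C2′/C2′–C3′ (one-carbon insertion into a 2-hydroxydeoxybenzoin) and at C4′–C4′a (Friedel–Crafts acylation of a 2,6-dimethoxyphenoxy ring). The C7–O bond of the chlorinated half is traced back to C7–F.
- The pyranone of the chlorinated half is then cut at C3–C4, O1–C2 and O1–C8a, giving an arylacetaldehyde enamine and 3-chloro-2,4-difluorobenzoyl chloride. The diaryl ether C–O bond is cut last (2,6-dimethoxyphenol plus 4-fluorobenzaldehyde).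
- Enabling feature: ring A of the chlorinated isoflavone carries O1 on C8a, Cl on C8 and OH on C7, three neighbouring carbons next to C4a. This is the 2-F/3-Cl/4-F array of commercial 3-chloro-2,4-difluorobenzoic acid: the ortho fluoride is the leaving group for ring closure and the para fluoride a masked hydroxyl.
- Forward order: diaryl ether, homologation to the enamine, pyranone ring C of the chlorinated half (key step), fluoride-to-methoxide exchange, acylation and closure of pyranone ring C′ of the daidzein half, global demethylation.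
- Stereochemistry: the target has no stereocentre. The only stereo-element on the way, the E enamine double bond, is set thermodynamically and is consumed in the key step.

Key step: step 5

Remark: enol ether 4 is carried as an E/Z mixture, since both isomers give the same aldehyde. The Wittig salt, morpholine, DMF-DMA and 13 are taken as commercial. Primed locants refer to the daidzein half.

**Step 1**
Reactants: 1 (2,6-dimethoxyphenol) and 2 (4-fluorobenzaldehyde)
Product: 3 4-(2,6-dimethoxyphenoxy)benzaldehyde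
Conditions: K2CO3, DMF, 120 °C
Reagents that add atoms: none
Why: SNAr, in which the phenoxide of 1 adds para to the formyl group of 2 and fluoride leaves, a standard diaryl ether synthesis that tolerates the two ortho methoxy groups because the electrophile is unhindered.

**Step 2**
Reactants: 3 (4-(2,6-dimethoxyphenoxy)benzaldehyde)
Product: 4 1,3-dimethoxy-2-[4-(2-methoxyethenyl)phenoxy]benzene (E/Z mixture)
Conditions: MeOCH2PPh3Cl, KOtBu, THF, 0 °C to rt
Reagents that add atoms: (methoxymethyl)triphenylphosphonium chloride, COC[P+](c1ccccc1)(c1ccccc1)c1ccccc1.[Cl-]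
Why: Wittig methoxymethylenation of a non-enolisable aromatic aldehyde gives the one-carbon-homologated enol ether, whose E/Z ratio is irrelevant because both isomers hydrolyse to the same aldehyde.

**Step 3**
Reactants: 4 (1,3-dimethoxy-2-[4-(2-methoxyethenyl)phenoxy]benzene)
Product: 6 4-[(E)-2-[4-(2,6-dimethoxyphenoxy)phenyl]ethenyl]morpholine, via arylacetaldehyde 5 (not isolated)
Conditions: 2 M aq HCl, THF, 50 °C; then morpholine, MgSO4, toluene, rt
Reagents that add atoms: morpholine, C1COCCN1
Why: Acid hydrolysis of the enol ether frees the arylacetaldehyde, which is condensed without storage with the secondary amine to the styrene-conjugated enamine (enamine formation), the E geometry being the thermodynamic one.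

**Step 4**
Reactants: 7 (3-chloro-2,4-difluorobenzoic acid)
Product: 8 3-chloro-2,4-difluorobenzoyl chloride
Conditions: SOCl2, cat. DMF, toluene, 70 °C
Reagents that add atoms: thionyl chloride, O=S(Cl)Cl
Why: Standard acid chloride formation with SOCl2 under Vilsmeier-type DMF catalysis, to which the aryl fluorides and the aryl chloride are inert.

**Step 5**
Reactants: 6 (4-[(E)-2-[4-(2,6-dimethoxyphenoxy)phenyl]ethenyl]morpholine) and 8 (3-chloro-2,4-difluorobenzoyl chloride)
Product: 11 8-chloro-3-[4-(2,6-dimethoxyphenoxy)phenyl]-7-fluoro-4H-chromen-4-one, via morpholino enaminone 9 (not isolated), via hydroxymethylene ketone 10 (not isolated)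
Conditions: Et3N, CH2Cl2, 0 °C to rt; then 1 M aq HCl, THF, rt (aqueous layer discarded); then K2CO3, DMF, 60 °C
Reagents that add atoms: water, O
Why: The electron-rich β-carbon of enamine 6, which already carries the aryl group, attacks acid chloride 8 (Stork enamine C-acylation) and Et3N deprotonates the iminium ion to the vinylogous amide 9, which forms C3–C4. Dilute acid then exchanges morpholine for oxygen to give the enolised formyl ketone 10 (O1–C2) and carries the amine into the aqueous phase, so that no nitrogen nucleophile is left to attack the para fluoride. With K2CO3 in DMF the enolate oxygen adds to the fluorine-bearing carbon ortho to the ketone and fluoride leaves through a Meisenheimer intermediate (intramolecular SNAr, O1–C8a), closing the six-membered pyranone by exo attack of oxygen on the aryl carbon. The closest known reactions are the cycloaracylation of aminoacrylates with 2-fluorobenzoyl chlorides used for 4-quinolones and the base-mediated chromone formation from 1-(2-fluoroaryl)-1,3-dicarbonyl compounds. No stereocentre is created; the selectivity needed is ortho- over para-fluoride displacement, secured because only the ortho C–F lies within reach of the tethered enolate oxygen and is activated by the adjacent ketone and the flanking chlorine, while the para C–F meets only carbonate.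

**Step 6**
Reactants: 11 (8-chloro-3-[4-(2,6-dimethoxyphenoxy)phenyl]-7-fluoro-4H-chromen-4-one)
Product: 12 8-chloro-3-[4-(2,6-dimethoxyphenoxy)phenyl]-7-methoxy-4H-chromen-4-one
Conditions: NaOMe, MeOH/THF, 0 to 50 °C
Reagents that add atoms: sodium methoxide, C[O-].[Na+]
Why: SNAr, since C7 is para to the C4 carbonyl and ortho to chlorine so that methoxide displaces the remaining fluoride irreversibly, whereas addition at C2 of the pyranone is reversible under anhydrous conditions and the C8 chloride, meta to the carbonyl, is not activated.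

**Step 7**
Reactants: 12 (8-chloro-3-[4-(2,6-dimethoxyphenoxy)phenyl]-7-methoxy-4H-chromen-4-one) and 13 (4-methoxyphenylacetyl chloride)
Product: 14 8-chloro-3-(4-{2,6-dimethoxy-3-[(4-methoxyphenyl)acetyl]phenoxy}phenyl)-7-methoxy-4H-chromen-4-one
Conditions: AlCl3, CH2Cl2, 0 °C
Reagents that add atoms: none
Why: Friedel–Crafts acylation, in which the 2,6-dimethoxyphenoxy ring is the only strongly activated arene and, like 1,2,3-trimethoxybenzene, reacts para to one methoxy and ortho to the other (C3, equivalent to C5 by symmetry), while the AlCl3-complexed chromone and the phenylene ring attached to it are deactivated.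

**Step 8**
Reactants: 14 (8-chloro-3-(4-{2,6-dimethoxy-3-[(4-methoxyphenyl)acetyl]phenoxy}phenyl)-7-methoxy-4H-chromen-4-one)
Product: 15 8-chloro-3-(4-{2-hydroxy-6-methoxy-3-[(4-methoxyphenyl)acetyl]phenoxy}phenyl)-7-methoxy-4H-chromen-4-one
Conditions: BCl3, CH2Cl2, −78 to 0 °C; then H2O
Reagents that add atoms: none
Why: Chelation-controlled ortho-demethylation, in which BCl3 bridges the ketone oxygen and the neighbouring methoxy oxygen and cleaves only that methyl ether, leaving the three non-chelating methoxy groups and the diaryl ether untouched.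

**Step 9**
Reactants: 15 (8-chloro-3-(4-{2-hydroxy-6-methoxy-3-[(4-methoxyphenyl)acetyl]phenoxy}phenyl)-7-methoxy-4H-chromen-4-one)
Product: 17 8-chloro-7-methoxy-3-(4-{[7-methoxy-3-(4-methoxyphenyl)-4-oxo-4H-chromen-8-yl]oxy}phenyl)-4H-chromen-4-one, via dimethylamino enaminone 16 (not isolated)
Conditions: DMF-DMA, toluene, 100 °C
Reagents that add atoms: N,N-dimethylformamide dimethyl acetal, COC(OC)N(C)C
Why: Classical isoflavone closure of a 2-hydroxydeoxybenzoin, in which DMF-DMA condenses at the activated methylene to the enaminone and the phenol then adds to its β-carbon and expels dimethylamine (addition–elimination) to form the second pyranone.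

**Step 10**
Reactants: 17 (8-chloro-7-methoxy-3-(4-{[7-methoxy-3-(4-methoxyphenyl)-4-oxo-4H-chromen-8-yl]oxy}phenyl)-4H-chromen-4-one)
Product: 18 bisoflavolin J, 8-chloro-7-hydroxy-3-(4-{[7-hydroxy-3-(4-hydroxyphenyl)-4-oxo-4H-chromen-8-yl]oxy}phenyl)-4H-chromen-4-one
Conditions: BBr3, CH2Cl2, −78 °C to rt; then H2O
Reagents that add atoms: none
Why: BBr3 cleavage of aryl methyl ethers should release the three phenols, while the diaryl ether, the aryl chloride and both chromone cores are stable to the Lewis acid and to the aqueous work-up.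

**Compound list**
1 | 2,6-dimethoxyphenol | COc1cccc(OC)c1O | starting material
2 | 4-fluorobenzaldehyde | O=Cc1ccc(F)cc1 | starting material
3 | 4-(2,6-dimethoxyphenoxy)benzaldehyde | COc1cccc(OC)c1Oc1ccc(C=O)cc1 | intermediate
4 | 1,3-dimethoxy-2-[4-(2-methoxyethenyl)phenoxy]benzene (E/Z mixture) | COC=Cc1ccc(Oc2c(OC)cccc2OC)cc1 | intermediate
5 | 2-[4-(2,6-dimethoxyphenoxy)phenyl]acetaldehyde | O=CCc1ccc(Oc2c(OC)cccc2OC)cc1 | intermediate (not isolated)
6 | 4-[(E)-2-[4-(2,6-dimethoxyphenoxy)phenyl]ethenyl]morpholine | COc1cccc(OC)c1Oc1ccc(/C=C/N2CCOCC2)cc1 | intermediate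
7 | 3-chloro-2,4-difluorobenzoic acid | OC(=O)c1ccc(F)c(Cl)c1F | starting material
8 | 3-chloro-2,4-difluorobenzoyl chloride | O=C(Cl)c1ccc(F)c(Cl)c1F | intermediate
9 | 1-(3-chloro-2,4-difluorophenyl)-2-[4-(2,6-dimethoxyphenoxy)phenyl]-3-(morpholin-4-yl)prop-2-en-1-one (double-bond geometry not fixed) | COc1cccc(OC)c1Oc1ccc(C(=CN2CCOCC2)C(=O)c2ccc(F)c(Cl)c2F)cc1 | intermediate (not isolated)
10 | 1-(3-chloro-2,4-difluorophenyl)-2-[4-(2,6-dimethoxyphenoxy)phenyl]-3-hydroxyprop-2-en-1-one (enol of the formyl ketone) | COc1cccc(OC)c1Oc1ccc(C(=CO)C(=O)c2ccc(F)c(Cl)c2F)cc1 | intermediate (not isolated)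
11 | 8-chloro-3-[4-(2,6-dimethoxyphenoxy)phenyl]-7-fluoro-4H-chromen-4-one | O=c1c(-c2ccc(Oc3c(OC)cccc3OC)cc2)coc2c(Cl)c(F)ccc12 | intermediate
12 | 8-chloro-3-[4-(2,6-dimethoxyphenoxy)phenyl]-7-methoxy-4H-chromen-4-one | O=c1c(-c2ccc(Oc3c(OC)cccc3OC)cc2)coc2c(Cl)c(OC)ccc12 | intermediate
13 | 4-methoxyphenylacetyl chloride | COc1ccc(CC(=O)Cl)cc1 | starting material
14 | 8-chloro-3-(4-{2,6-dimethoxy-3-[(4-methoxyphenyl)acetyl]phenoxy}phenyl)-7-methoxy-4H-chromen-4-one | O=c1c(-c2ccc(Oc3c(OC)c(C(=O)Cc4ccc(OC)cc4)ccc3OC)cc2)coc2c(Cl)c(OC)ccc12 | intermediate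
15 | 8-chloro-3-(4-{2-hydroxy-6-methoxy-3-[(4-methoxyphenyl)acetyl]phenoxy}phenyl)-7-methoxy-4H-chromen-4-one | O=c1c(-c2ccc(Oc3c(O)c(C(=O)Cc4ccc(OC)cc4)ccc3OC)cc2)coc2c(Cl)c(OC)ccc12 | intermediate
16 | 8-chloro-3-(4-{3-[3-(dimethylamino)-2-(4-methoxyphenyl)prop-2-enoyl]-2-hydroxy-6-methoxyphenoxy}phenyl)-7-methoxy-4H-chromen-4-one (double-bond geometry not fixed) | O=c1c(-c2ccc(Oc3c(O)c(C(=O)C(=CN(C)C)c4ccc(OC)cc4)ccc3OC)cc2)coc2c(Cl)c(OC)ccc12 | intermediate (not isolated)
17 | 8-chloro-7-methoxy-3-(4-{[7-methoxy-3-(4-methoxyphenyl)-4-oxo-4H-chromen-8-yl]oxy}phenyl)-4H-chromen-4-one | O=c1c(-c2ccc(Oc3c(OC)ccc4c(=O)c(-c5ccc(OC)cc5)coc34)cc2)coc2c(Cl)c(OC)ccc12 | intermediate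
18 | bisoflavolin J | O=c1c(-c2ccc(Oc3c(O)ccc4c(=O)c(-c5ccc(O)cc5)coc34)cc2)coc2c(Cl)c(O)ccc12 | target

**Step count**
Total: 10 steps. Longest linear sequence: 9 steps (steps 1, 2, 3, 5, 6, 7, 8, 9, 10); step 4 is a one-step branch that supplies 8.

**Steps most likely to fail**

Step 5. The conjugated, aryl-substituted enamine may be acylated sluggishly or at nitrogen, and the formyl ketone may lose its formyl carbon by retro-Claisen cleavage before the ring closes. The fallback sets out from enol ether 4 and keeps the SNAr closure but makes the C3–C4 bond by enediolate acylation. Acid hydrolysis to aldehyde 5 and Pinnick oxidation (NaClO2, NaH2PO4, 2-methyl-2-butene, tBuOH/H2O) should give [4-(2,6-dimethoxyphenoxy)phenyl]acetic acid F1. Its dilithium enediolate (LiN(iPr)2, THF, −78 °C) would be C-acylated by acid chloride 8 to racemic 3-(3-chloro-2,4-difluorophenyl)-2-[4-(2,6-dimethoxyphenoxy)phenyl]-3-oxopropanoic acid F2, which is not isolated and should decarboxylate on acidic work-up to the deoxybenzoin 1-(3-chloro-2,4-difluorophenyl)-2-[4-(2,6-dimethoxyphenoxy)phenyl]ethanone F3. DMF-DMA in toluene at 90 °C would then give 1-(3-chloro-2,4-difluorophenyl)-2-[4-(2,6-dimethoxyphenoxy)phenyl]-3-(dimethylamino)prop-2-en-1-one F4. Subjected to the acid hydrolysis and K2CO3/DMF closure of step 5, F4 passes through 10 and comes back to the route at 11.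

Step 6. Methoxide may add to C2 of the pyranone and open ring C, with loss of the C2 carbon on prolonged exposure, faster than it displaces the fluoride. The fallback sets out from 11 and uses a weakly basic hydroxide surrogate. The oximate of (E)-benzaldoxime (Cs2CO3, DMSO, 70 °C) would displace the fluoride to give (E)-benzaldehyde O-{8-chloro-3-[4-(2,6-dimethoxyphenoxy)phenyl]-4-oxo-4H-chromen-7-yl}oxime F5, which is not isolated and should fragment under the same conditions to benzonitrile and the phenol 8-chloro-3-[4-(2,6-dimethoxyphenoxy)phenyl]-7-hydroxy-4H-chromen-4-one F6. O-Methylation (MeI, K2CO3, acetone) comes back to the route at 12.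

Step 7. The Lewis acid may be sequestered by the chromone carbonyl and the ether oxygens, may cleave a methyl ether early so that the freed phenol is O-acylated, or may promote decarbonylation of the arylacetyl cation, so that C-acylation stalls or loses site selectivity. The fallback sets out from 12 and replaces the acylation by halogenation and cross-coupling. Bromination with NBS in MeCN, para to a methoxy group of the dimethoxyphenoxy ring as with 1,2,3-trimethoxybenzene, should give 3-[4-(3-bromo-2,6-dimethoxyphenoxy)phenyl]-8-chloro-7-methoxy-4H-chromen-4-one F7. Stille coupling with tributyl(1-ethoxyvinyl)stannane (Pd(PPh3)4, toluene, 100 °C) would give 8-chloro-3-{4-[3-(1-ethoxyethenyl)-2,6-dimethoxyphenoxy]phenyl}-7-methoxy-4H-chromen-4-one F8, hydrolysed by dilute HCl to the methyl ketone 3-[4-(3-acetyl-2,6-dimethoxyphenoxy)phenyl]-8-chloro-7-methoxy-4H-chromen-4-one F9. Pd-catalysed α-arylation of F9 with 4-bromoanisole (Pd2(dba)3, Xantphos, K3PO4, toluene, 80 °C) comes back to the route at 14.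

**Further compounds**
F1 | step 5 | [4-(2,6-dimethoxyphenoxy)phenyl]acetic acid | COc1cccc(OC)c1Oc1ccc(CC(=O)O)cc1
F2 | step 5 | 3-(3-chloro-2,4-difluorophenyl)-2-[4-(2,6-dimethoxyphenoxy)phenyl]-3-oxopropanoic acid (racemic) | COc1cccc(OC)c1Oc1ccc(C(C(=O)O)C(=O)c2ccc(F)c(Cl)c2F)cc1
F3 | step 5 | 1-(3-chloro-2,4-difluorophenyl)-2-[4-(2,6-dimethoxyphenoxy)phenyl]ethanone | COc1cccc(OC)c1Oc1ccc(CC(=O)c2ccc(F)c(Cl)c2F)cc1
F4 | step 5 | 1-(3-chloro-2,4-difluorophenyl)-2-[4-(2,6-dimethoxyphenoxy)phenyl]-3-(dimethylamino)prop-2-en-1-one | COc1cccc(OC)c1Oc1ccc(C(=CN(C)C)C(=O)c2ccc(F)c(Cl)c2F)cc1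
F5 | step 6 | (E)-benzaldehyde O-{8-chloro-3-[4-(2,6-dimethoxyphenoxy)phenyl]-4-oxo-4H-chromen-7-yl}oxime | O=c1c(-c2ccc(Oc3c(OC)cccc3OC)cc2)coc2c(Cl)c(O/N=C/c3ccccc3)ccc12
F6 | step 6 | 8-chloro-3-[4-(2,6-dimethoxyphenoxy)phenyl]-7-hydroxy-4H-chromen-4-one | O=c1c(-c2ccc(Oc3c(OC)cccc3OC)cc2)coc2c(Cl)c(O)ccc12
F7 | step 7 | 3-[4-(3-bromo-2,6-dimethoxyphenoxy)phenyl]-8-chloro-7-methoxy-4H-chromen-4-one | O=c1c(-c2ccc(Oc3c(OC)c(Br)ccc3OC)cc2)coc2c(Cl)c(OC)ccc12
F8 | step 7 | 8-chloro-3-{4-[3-(1-ethoxyethenyl)-2,6-dimethoxyphenoxy]phenyl}-7-methoxy-4H-chromen-4-one | O=c1c(-c2ccc(Oc3c(OC)c(C(=C)OCC)ccc3OC)cc2)coc2c(Cl)c(OC)ccc12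
F9 | step 7 | 3-[4-(3-acetyl-2,6-dimethoxyphenoxy)phenyl]-8-chloro-7-methoxy-4H-chromen-4-one | O=c1c(-c2ccc(Oc3c(OC)c(C(C)=O)ccc3OC)cc2)coc2c(Cl)c(OC)ccc12
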